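At early times the readings of c(target) are small against the charge, 0.007 M at 17 min in the spring run, so watch instead the late readings of c(target).

| setting | noon | spring | midnight | summer |
|---|---|---|---|---|
| starting material | 0.400 M | 0.160 M | 0.600 M | 0.130 M |
| time |  |  |  | 100 min |

- noon run (time / min: [target] / M): 17: 0.067; 33: 0.169; 50: 0.193; 67: 0.215; 83: 0.213; 100: 0.216
- spring run (time / min: [target] / M): 17: 0.007; 33: 0.017; 50: 0.032; 67: 0.045; 83: 0.040; 100: 0.045
- midnight run (time / min: [target] / M): 17: 0.189; 33: 0.348; 50: 0.369; 67: 0.378; 83: 0.387; 100: 0.386

(standard deviation of a reading: 0.004 M)

- Overall: starting material -> target.
- Constant volume, constant temperature.
- An order is taken over about fifteen percent of the charge, up and down.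

- the exponent of [starting material] in the starting rate at the charge of the noon run (at the point where two percent of the starting material have become target) (one fixed amount of target, the same in the runs compared)
- target in the summer run at 100 min, as a share of the starting material charged

In the spring run your last 3 readings average 0.0433 M, a late share of 27.1% of the charge. Now turn the question round: for the summer run to reach half of its charge, target would have to stand at even odds with the charge that did not become target.

So carry the selectivity as late odds per molar: late share over the remaining share, divided by the charge. Spring's odds are 0.371, which gives 2.32 /M. If a route one order higher in c(starting material) races a first-order loss, the odds follow the mean c(starting material), and replacing that falling curve by a fixed fraction of the charge makes them proportional to the charge.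

To check the error of that replacement, take the noon run, whose last 3 readings average a late share of 53.7% and give 2.90 /M. That is 24.7% above the spring value, so I use spring, whose charge lies closer to summer's than noon's does.

The summer odds are then 0.302, short of even, and the share is 23.2%, if the summer run at 100 min is as far along as the late readings of the spring run.

The forecast gives 2.2 for the order and 22% for the share, reading “an accelerating reaction that is cut off”.

The simulation gives an order of 1.2, less than the forecast's, and a share of 22.8%.

    2 starting material ⇌ intermediate + starting material (0.1092 /M/min, 0.2886 /M/min)
    intermediate → target (0.02340 /min)
    starting material → decomposed substrate (0.03012 /min)
    starting material + target → 2 target (0.6360 /M/min)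

Read from that summer result, the odds per molar are 2.27 /M, beside the 2.32 /M carried from spring. The race is real: the summer run reaches 22.8% with the loss of starting material to decomposed substrate and 95.3% without it. That loss accounts for 94% of what is missing.

(The earlier runs and the new flask were generated by integration for an exercise, noise included.)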